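**Strategy.** Everything rests on building ring A from two open chains rather than alkylating a phloroglucinol. The O5/C6-geranyl/O7-methyl array of ring A is the imprint of an O-methylated 2-geranylacetoacetate. C4a and C8a are the two carbons of an alkyne that already carries C4 (ketone), C3 and the C2 carbinol centre. One Diels–Alder/aromatisation step joins silyl ketene acetal diene 14 to bromoynone 8. It forms C8–C8a and C4a–C5, closes ring A, and places OH, geranyl, OMe and Br without any C6/C8 ambiguity. C2 is set earlier by asymmetric hydrogenation. Ring C is closed last by O-arylation at C8a–Br, leaving the C2–O bond intact.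

Key step: step 9

Assumption: geranyl means (2E)-3,7-dimethylocta-2,6-dien-1-yl. Compound 11 is racemic at its alpha carbon, 12–14 may be E/Z mixtures at the enol ether or ketene acetal bond, and 15 may be an epimer mixture at its ketal carbon (one isomer is drawn). All of these elements vanish when ring A becomes aromatic.

Design points:
- O2 carries TBS so that it survives the weakly acidic aromatisation of step 9.
- Bromine replaces the C-silyl group directly, so no free terminal ynone is handled.
- O5 is deliberately left unprotected after step 9. As its phenoxide it turns the C4 ketone into a vinylogous carboxylate and lowers the acidity of C3–H during the basic ring closure.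

**Step 1**
Reactants: 1 ethyl 3-(3,4-dimethoxyphenyl)-3-oxopropanoate
Product: 2 ethyl (3S)-3-(3,4-dimethoxyphenyl)-3-hydroxypropanoate
Conditions: H2 (30 bar), [RuCl(p-cymene)((R)-SEGPHOS)]Cl (0.5 mol %), EtOH, 60 °C
Reagents that add atoms: none
Why: Noyori asymmetric hydrogenation of a beta-keto ester, in which the ester carbonyl chelates ruthenium and the (R)-biaryl diphosphine directs hydrogen to the face that gives (R)-3-hydroxybutanoate from acetoacetate, which here is the (S)-carbinol because aryl outranks CH2CO2Et; this centre becomes C2 of the target.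

**Step 2**
Reactants: 2 ethyl (3S)-3-(3,4-dimethoxyphenyl)-3-hydroxypropanoate
Product: 3 (3S)-3-(3,4-dimethoxyphenyl)-3-hydroxy-N-methoxy-N-methylpropanamide
Conditions: MeNH(OMe)·HCl, i-PrMgCl, THF, −20 → 0 °C; aq NH4Cl
Reagents that add atoms: N,O-dimethylhydroxylamine hydrochloride, CNOC.Cl
Why: Direct ester-to-Weinreb-amide aminolysis by the magnesium amide; running it on the free alcohol leaves the beta oxygen as a magnesium alkoxide, which is no leaving group, so elimination to the cinnamamide is avoided and the carbinol centre is untouched.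

**Step 3**
Reactants: 3 (3S)-3-(3,4-dimethoxyphenyl)-3-hydroxy-N-methoxy-N-methylpropanamide
Product: 4 (3S)-3-(tert-butyldimethylsilyloxy)-3-(3,4-dimethoxyphenyl)-N-methoxy-N-methylpropanamide
Conditions: TBSCl, imidazole, DMF, rt
Reagents that add atoms: tert-butyldimethylsilyl chloride, CC(C)(C)[Si](C)(C)Cl
Why: Standard imidazole-promoted O-silylation of a secondary alcohol, which reacts at oxygen only and so keeps the configuration.

**Step 4**
Reactants: 5 trimethylsilylacetylene; 4 (3S)-3-(tert-butyldimethylsilyloxy)-3-(3,4-dimethoxyphenyl)-N-methoxy-N-methylpropanamide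
Product: 7 (5S)-5-(tert-butyldimethylsilyloxy)-5-(3,4-dimethoxyphenyl)-1-(trimethylsilyl)pent-1-yn-3-one, via lithium (trimethylsilyl)acetylide 6 (not isolated)
Conditions: 5, n-BuLi, THF, −78 °C; then 4, −78 → 0 °C; aq NH4Cl
Reagents that add atoms: n-butyllithium, [Li]CCCC (supplies only the lithium of 6)
Why: Weinreb ketone synthesis, in which the chelated tetrahedral adduct holds until the quench, so the weakly basic acetylide adds once and gives the ynone without over-addition or loss of the beta-silyloxy group.

**Step 5**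
Reactants: 7 (5S)-5-(tert-butyldimethylsilyloxy)-5-(3,4-dimethoxyphenyl)-1-(trimethylsilyl)pent-1-yn-3-one
Product: 8 (5S)-1-bromo-5-(tert-butyldimethylsilyloxy)-5-(3,4-dimethoxyphenyl)pent-1-yn-3-one
Conditions: NBS (1.05 equiv), AgNO3 (10 mol %), acetone, rt, dark
Reagents that add atoms: N-bromosuccinimide, O=C1CCC(=O)N1Br
Why: Silver-catalysed bromodesilylation of a 1-silylalkyne, in which the silver acetylide takes bromine from NBS much faster than the dimethoxyphenyl ring reacts in acetone with only a slight excess of NBS, and no base-sensitive terminal ynone has to be isolated.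

**Step 6**
Reactants: 9 methyl acetoacetate (excess); 10 geranyl bromide
Product: 11 methyl 2-geranylacetoacetate (racemic)
Conditions: K2CO3, acetone, reflux
Reagents that add atoms: none
Why: Acetoacetic ester C-alkylation, in which the soft stabilised enolate displaces the primary allylic bromide by SN2 without allylic shift, so the (E)-alkene is kept, and the excess of 9 limits dialkylation.

**Step 7**
Reactants: 11 methyl 2-geranylacetoacetate
Product: 12 methyl 2-geranyl-3-methoxybut-2-enoate
Conditions: HC(OMe)3, TsOH·H2O (2 mol %), MeOH, 50 °C; Et3N quench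
Reagents that add atoms: trimethyl orthoformate, COC(OC)OC
Why: Orthoformate ketalisation followed by loss of methanol into conjugation with the ester, the usual route to 3-alkoxy-2-enoates; catalytic sulfonic acid of the strength used to ketalise geranylacetone leaves the trisubstituted alkenes alone.

**Step 8**
Reactants: 12 methyl 2-geranyl-3-methoxybut-2-enoate
Product: 14 2-geranyl-1,3-dimethoxy-1-(trimethylsilyloxy)buta-1,3-diene, via lithium dienolate 13 (not isolated)
Conditions: LDA (commercial solution), THF, −78 °C; TMSCl, −78 → 0 °C; evaporation, dry pentane, filtration; used at once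
Reagents that add atoms: chlorotrimethylsilane, C[Si](C)(C)Cl; lithium diisopropylamide, CC(C)N([Li])C(C)C (supplies only the lithium of 13)
Why: Kinetic gamma-deprotonation of the C4 methyl group gives the extended ester enolate, which the hard chlorosilane traps on oxygen; this is the standard preparation of 1,3-dioxygenated vinylketene silyl acetals.

**Step 9**
Reactants: 8 (5S)-1-bromo-5-(tert-butyldimethylsilyloxy)-5-(3,4-dimethoxyphenyl)pent-1-yn-3-one; 14 2-geranyl-1,3-dimethoxy-1-(trimethylsilyloxy)buta-1,3-diene (1.6 equiv)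
Product: 16 (3S)-1-(2-bromo-5-geranyl-6-hydroxy-4-methoxyphenyl)-3-(tert-butyldimethylsilyloxy)-3-(3,4-dimethoxyphenyl)propan-1-one, via cyclohexa-1,4-diene ketal adduct 15 (not isolated)
Conditions: toluene, Ar, dark, 0 → 45 °C; then THF/0.1 M aq HCl, 0 °C
Reagents that add atoms: none
Why: The CH2 terminus of 14 (future C8), which receives the electron push of both the ketene acetal and the C7 methoxy group, bonds to the bromine-bearing beta carbon of ynone 8 (C8a), and the ketene acetal carbon (C5) bonds to the alpha carbon (C4a) in a strongly asynchronous Diels–Alder reaction. Ring A is thereby closed by an intermolecular [4+2] cycloaddition in which four diene carbons and the two alkyne carbons become the six ring atoms. The closest known reaction type is the addition of 1,3-dioxygenated vinylketene silyl acetals to acetylenic ketones, acetylenic esters and bromoalkynes with aromatisation of the 1,4-cyclohexadiene formed. In adduct 15 cold dilute acid cleaves the O–Si bond first, the hemiketal expels methanol and the dienone tautomerises, so O5 ends as the hydrogen-bonded phenol while O7 stays methylated and the vinylic C8a–Br bond is kept. No lasting stereocentre is created (the ketal carbon of 15 becomes aromatic C5), and the silyloxy centre, three bonds from the alkyne, is not touched by neutral and then weakly acidic conditions. The only selectivity required is orientation, which is secured by the matched polarisation of the carbonyl-activated beta carbon and the most nucleophilic diene terminus, while geranyl is fixed at C6 beforehand because it sits on C2 of the diene.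

**Step 10**
Reactants: 16 (3S)-1-(2-bromo-5-geranyl-6-hydroxy-4-methoxyphenyl)-3-(tert-butyldimethylsilyloxy)-3-(3,4-dimethoxyphenyl)propan-1-one
Product: 17 (3S)-1-(2-bromo-5-geranyl-6-hydroxy-4-methoxyphenyl)-3-(3,4-dimethoxyphenyl)-3-hydroxypropan-1-one
Conditions: TBAF/AcOH (1:1), THF, 0 °C → rt
Reagents that add atoms: none
Why: Fluoride cleavage of the silyl ether under acetic acid buffering stays close to neutral, so the beta oxygen is not eliminated (a base problem) and the electron-rich benzylic C–O bond is not ionised (an acid problem), and the configuration is kept.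

**Step 11**
Reactants: 17 (3S)-1-(2-bromo-5-geranyl-6-hydroxy-4-methoxyphenyl)-3-(3,4-dimethoxyphenyl)-3-hydroxypropan-1-one
Product: 18 (2S)-2-(3,4-dimethoxyphenyl)-6-geranyl-5-hydroxy-7-methoxychroman-4-one (CNP0310479.1)
Conditions: CuI (15 mol %), 1,10-phenanthroline (30 mol %), Cs2CO3 (2.5 equiv), 4 Å molecular sieves, toluene, Ar, 90 °C, stopped at full conversion; cold pH 6 buffer
Reagents that add atoms: none
Why: Ullmann-type intramolecular O-arylation of a secondary alcohol by an aryl bromide, helped by the ortho acyl group and the six-membered closure; only O–H and C8a–Br change, so C2 stays (S), and the O5 phenoxide formed first suppresses C3 deprotonation and with it dehydration, retro-aldol cleavage and opening of the flavanone.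

**Compound list**
1 | ethyl 3-(3,4-dimethoxyphenyl)-3-oxopropanoate | CCOC(=O)CC(=O)c1ccc(OC)c(OC)c1 | starting material
2 | ethyl (3S)-3-(3,4-dimethoxyphenyl)-3-hydroxypropanoate | COc1ccc([C@@H](O)CC(=O)OCC)cc1OC | intermediate
3 | (3S)-3-(3,4-dimethoxyphenyl)-3-hydroxy-N-methoxy-N-methylpropanamide | COc1ccc([C@@H](O)CC(=O)N(C)OC)cc1OC | intermediate
4 | (3S)-3-(tert-butyldimethylsilyloxy)-3-(3,4-dimethoxyphenyl)-N-methoxy-N-methylpropanamide | COc1ccc([C@@H](O[Si](C)(C)C(C)(C)C)CC(=O)N(C)OC)cc1OC | intermediate
5 | trimethylsilylacetylene | C#C[Si](C)(C)C | starting material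
6 | lithium (trimethylsilyl)acetylide | [Li]C#C[Si](C)(C)C | intermediate
7 | (5S)-5-(tert-butyldimethylsilyloxy)-5-(3,4-dimethoxyphenyl)-1-(trimethylsilyl)pent-1-yn-3-one | COc1ccc([C@@H](O[Si](C)(C)C(C)(C)C)CC(=O)C#C[Si](C)(C)C)cc1OC | intermediate
8 | (5S)-1-bromo-5-(tert-butyldimethylsilyloxy)-5-(3,4-dimethoxyphenyl)pent-1-yn-3-one | COc1ccc([C@@H](O[Si](C)(C)C(C)(C)C)CC(=O)C#CBr)cc1OC | intermediate
9 | methyl acetoacetate | COC(=O)CC(C)=O | starting material
10 | geranyl bromide, (2E)-1-bromo-3,7-dimethylocta-2,6-diene | CC(C)=CCC/C(C)=C/CBr | starting material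
11 | methyl 2-geranylacetoacetate (racemic) | COC(=O)C(C/C=C(\C)CCC=C(C)C)C(C)=O | intermediate
12 | methyl 2-geranyl-3-methoxybut-2-enoate ((2E) isomer drawn) | COC(=O)/C(C/C=C(\C)CCC=C(C)C)=C(/OC)C | intermediate
13 | lithium dienolate of 12 (lithium 2-geranyl-1,3-dimethoxybuta-1,3-dien-1-olate) | C=C(OC)/C(C/C=C(\C)CCC=C(C)C)=C(/OC)O[Li] | intermediate
14 | 2-geranyl-1,3-dimethoxy-1-(trimethylsilyloxy)buta-1,3-diene ((1Z) isomer drawn) | C=C(OC)/C(C/C=C(\C)CCC=C(C)C)=C(/OC)O[Si](C)(C)C | intermediate
15 | cyclohexa-1,4-diene adduct: (3S)-1-[2-bromo-5-geranyl-4,6-dimethoxy-6-(trimethylsilyloxy)cyclohexa-1,4-dien-1-yl]-3-(tert-butyldimethylsilyloxy)-3-(3,4-dimethoxyphenyl)propan-1-one | COc1ccc([C@@H](O[Si](C)(C)C(C)(C)C)CC(=O)C2=C(Br)CC(OC)=C(C/C=C(\C)CCC=C(C)C)C2(OC)O[Si](C)(C)C)cc1OC | intermediate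
16 | (3S)-1-(2-bromo-5-geranyl-6-hydroxy-4-methoxyphenyl)-3-(tert-butyldimethylsilyloxy)-3-(3,4-dimethoxyphenyl)propan-1-one | COc1ccc([C@@H](O[Si](C)(C)C(C)(C)C)CC(=O)c2c(Br)cc(OC)c(C/C=C(\C)CCC=C(C)C)c2O)cc1OC | intermediate
17 | (3S)-1-(2-bromo-5-geranyl-6-hydroxy-4-methoxyphenyl)-3-(3,4-dimethoxyphenyl)-3-hydroxypropan-1-one | COc1ccc([C@@H](O)CC(=O)c2c(Br)cc(OC)c(C/C=C(\C)CCC=C(C)C)c2O)cc1OC | intermediate
18 | (2S)-2-(3,4-dimethoxyphenyl)-6-geranyl-5-hydroxy-7-methoxychroman-4-one | COc1ccc([C@@H]2CC(=O)c3c(cc(OC)c(C/C=C(\C)CCC=C(C)C)c3O)O2)cc1OC | target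

**Total step count:** 11.
**Longest linear sequence:** 8 steps (steps 1–5, then 9–11). The diene branch (steps 6–8) joins at step 9.

**Steps most likely to fail**

**Step 9.** Three things may go wrong:
- The electron-rich diene may attack bromine.
- It may add at C8a and expel bromide before the second bond forms.
- The crowded 2-substituted diene may react too slowly for the heat-sensitive bromoynone.

The fallback takes ring A from an arene and uses no cycloaddition. It sets out from 10 and 4 and comes back at 18. Commercial 1-chloro-3,5-dimethoxybenzene is lithiated between its two methoxy groups (n-BuLi, THF, 0 °C) and alkylated with 10. This gives 5-chloro-2-geranyl-1,3-dimethoxybenzene F1, whose two remaining ring positions are equivalent. A second lithiation next to chlorine (s-BuLi, TMEDA, THF, −78 °C) and acylation by Weinreb amide 4 gives (3S)-3-(tert-butyldimethylsilyloxy)-1-(2-chloro-5-geranyl-4,6-dimethoxyphenyl)-3-(3,4-dimethoxyphenyl)propan-1-one F2. MgI2 etherate removes only the methyl ether that can chelate to the ketone and gives (3S)-3-(tert-butyldimethylsilyloxy)-1-(2-chloro-5-geranyl-6-hydroxy-4-methoxyphenyl)-3-(3,4-dimethoxyphenyl)propan-1-one F3. TBAF/AcOH then gives (3S)-1-(2-chloro-5-geranyl-6-hydroxy-4-methoxyphenyl)-3-(3,4-dimethoxyphenyl)-3-hydroxypropan-1-one F4. Intramolecular etherification of the aryl chloride closes ring C to 18 (Pd(OAc)2, 2-(di-tert-butylphosphino)-1,1'-binaphthyl, Cs2CO3, toluene, 70 °C).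

**Step 11.** Under carbonate at 90 °C the beta-hydroxy ketone may dehydrate or undergo retro-aldol cleavage faster than the C–O bond forms. Long heating could also open and re-close the flavanone with erosion at C2.

The fallback takes the carbonyl out of play during ring closure. It sets out from 16 and comes back at 18. NaBH4 (THF/MeOH, 0 °C) reduces the ketone to (1RS,3S)-1-(2-bromo-5-geranyl-6-hydroxy-4-methoxyphenyl)-3-(tert-butyldimethylsilyloxy)-3-(3,4-dimethoxyphenyl)propan-1-ol F5. TBAF (THF) gives (1RS,3S)-1-(2-bromo-5-geranyl-6-hydroxy-4-methoxyphenyl)-3-(3,4-dimethoxyphenyl)propane-1,3-diol F6. The same CuI/1,10-phenanthroline/Cs2CO3 closure then acts on a substrate without an acidic C3–H. Only O2 can reach C8a through a six-membered ring, since O4 would need a four-membered one. The product is (2S,4RS)-2-(3,4-dimethoxyphenyl)-6-geranyl-7-methoxychromane-4,5-diol F7. MnO2 (CH2Cl2, rt) re-oxidises the benzylic C4 alcohol to 18 under neutral conditions.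

**Step 7.** Ketalisation of the hindered alpha-branched ketone may be slow. That would force long acid exposure, and protonation and cyclisation of the geranyl chain could then set in.

**Further compounds**
F1 | step 9 | 5-chloro-2-geranyl-1,3-dimethoxybenzene | COc1cc(Cl)cc(OC)c1C/C=C(\C)CCC=C(C)C
F2 | step 9 | (3S)-3-(tert-butyldimethylsilyloxy)-1-(2-chloro-5-geranyl-4,6-dimethoxyphenyl)-3-(3,4-dimethoxyphenyl)propan-1-one | COc1ccc([C@@H](O[Si](C)(C)C(C)(C)C)CC(=O)c2c(Cl)cc(OC)c(C/C=C(\C)CCC=C(C)C)c2OC)cc1OC
F3 | step 9 | (3S)-3-(tert-butyldimethylsilyloxy)-1-(2-chloro-5-geranyl-6-hydroxy-4-methoxyphenyl)-3-(3,4-dimethoxyphenyl)propan-1-one | COc1ccc([C@@H](O[Si](C)(C)C(C)(C)C)CC(=O)c2c(Cl)cc(OC)c(C/C=C(\C)CCC=C(C)C)c2O)cc1OC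
F4 | step 9 | (3S)-1-(2-chloro-5-geranyl-6-hydroxy-4-methoxyphenyl)-3-(3,4-dimethoxyphenyl)-3-hydroxypropan-1-one | COc1ccc([C@@H](O)CC(=O)c2c(Cl)cc(OC)c(C/C=C(\C)CCC=C(C)C)c2O)cc1OC
F5 | step 11 | (1RS,3S)-1-(2-bromo-5-geranyl-6-hydroxy-4-methoxyphenyl)-3-(tert-butyldimethylsilyloxy)-3-(3,4-dimethoxyphenyl)propan-1-ol | COc1ccc([C@@H](O[Si](C)(C)C(C)(C)C)CC(O)c2c(Br)cc(OC)c(C/C=C(\C)CCC=C(C)C)c2O)cc1OC
F6 | step 11 | (1RS,3S)-1-(2-bromo-5-geranyl-6-hydroxy-4-methoxyphenyl)-3-(3,4-dimethoxyphenyl)propane-1,3-diol | COc1ccc([C@@H](O)CC(O)c2c(Br)cc(OC)c(C/C=C(\C)CCC=C(C)C)c2O)cc1OC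
F7 | step 11 | (2S,4RS)-2-(3,4-dimethoxyphenyl)-6-geranyl-7-methoxychromane-4,5-diol | COc1ccc([C@@H]2CC(O)c3c(cc(OC)c(C/C=C(\C)CCC=C(C)C)c3O)O2)cc1OC
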